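## Retrosynthetic overview

- Last operation: release the primary OH from its trityl ether under conditions that do not let the 2-O-acyl group migrate.
- C2–O ester bond: invertive Mitsunobu esterification of the secondary alcohol with unprotected 4-hydroxybenzoic acid; the stereocentre comes from (S)-glycidyl trityl ether and is inverted once.
- Ether C–O bond: the alkoxide of (4E,6E,8E)-dodeca-4,6,8-trien-1-ol opens the epoxide at its CH2 terminus.
- Key C3–C4 bond: the zinc homoenolate of ethyl propanoate (β-carbon as nucleophile) is coupled with an (E,E,E)-iodotriene (Negishi); the ester is then reduced to the trienol.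
- The iodotriene comes from (2E,4E)-octa-2,4-dienal by Takai iodo-olefination. No ring is formed: the arene is bought and the epoxide is only opened.

Assumption: (2E,4E)-octa-2,4-dienal, ethyl 3-iodopropanoate, (S)-glycidyl trityl ether and 4-hydroxybenzoic acid are bought as such; all polyenes are handled under argon in the dark.

## Route

Step 1
Reactants: 1 (2E,4E)-octa-2,4-dienal
Product: 2 (1E,3E,5E)-1-iodonona-1,3,5-triene
Conditions: CHI3 (2 equiv), CrCl2 (6 equiv), dioxane/THF 6:1, 0 °C to rt, dark; used at once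
Reagents that add atoms: iodoform, IC(I)I
Why: Takai–Utimoto iodo-olefination, in which the gem-dichromium species from CHI3/CrCl2 adds to the aldehyde and eliminates to the (E)-vinyl iodide (E-selectivity raised by dioxane) while the existing (E,E)-diene is untouched.

Step 2
Reactants: 2 (1E,3E,5E)-1-iodonona-1,3,5-triene; 3 ethyl 3-iodopropanoate
Product: 5 ethyl (4E,6E,8E)-dodeca-4,6,8-trienoate, via zinc homoenolate 4 (not isolated)
Conditions: 3 (1.5 equiv), Zn dust (activated with BrCH2CH2Br/TMSCl), THF, 35 °C, 4 h; then 2, Pd(PPh3)4 (5 mol %), THF/DMA 2:1, 25 °C, dark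
Reagents that add atoms: none
Why: Negishi cross-coupling of a carbonyl-chelated β-zincio ester (zinc homoenolate), in which the normally electrophilic β-carbon of the propanoate reacts as the nucleophile and is joined to the electrophilic sp2 carbon of the iodotriene with retention of all three alkene geometries.

Step 3
Reactants: 5 ethyl (4E,6E,8E)-dodeca-4,6,8-trienoate
Product: 6 (4E,6E,8E)-dodeca-4,6,8-trien-1-ol
Conditions: LiAlH4 (1.0 equiv), Et2O, 0 °C, 30 min; Fieser work-up
Reagents that add atoms: none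
Why: hydride reduction of an ester whose carbonyl is not conjugated to the triene, so the hydrocarbon triene is inert at 0 °C.

Step 4
Reactants: 6 (4E,6E,8E)-dodeca-4,6,8-trien-1-ol; 7 (S)-glycidyl trityl ether
Product: 9 (2S)-1-[(4E,6E,8E)-dodeca-4,6,8-trien-1-yloxy]-3-(trityloxy)propan-2-ol, via sodium alkoxide 8 (not isolated)
Conditions: 6 (1.2 equiv), NaH (1.2 equiv), DMF, 0 °C to rt; then 7 (1.0 equiv), 60 °C, 8 h; water quench; excess 6 recovered
Reagents that add atoms: none
Why: base-mediated SN2 epoxide opening at the unhindered CH2 terminus, so the C2–O bond is never broken and the configuration of 7 is carried unchanged into 9; the trityl group cannot migrate under base.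

Step 5
Reactants: 9 (2S)-1-[(4E,6E,8E)-dodeca-4,6,8-trien-1-yloxy]-3-(trityloxy)propan-2-ol; 10 4-hydroxybenzoic acid
Product: 11 (2R)-1-[(4E,6E,8E)-dodeca-4,6,8-trien-1-yloxy]-3-(trityloxy)propan-2-yl 4-hydroxybenzoate
Conditions: 10 (1.5 equiv), PPh3 (1.6 equiv), DIAD (1.5 equiv, added last, dropwise), THF, 0 °C to rt, dark
Reagents that add atoms: none
Why: Mitsunobu esterification, in which only the carboxylic acid (pKa about 4.5, against about 9.3 for the phenol) protonates the betaine and its carboxylate displaces the oxyphosphonium group by SN2 with clean inversion at C2, which sets the final configuration without protecting the phenol.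

Step 6
Reactants: 11 (2R)-1-[(4E,6E,8E)-dodeca-4,6,8-trien-1-yloxy]-3-(trityloxy)propan-2-yl 4-hydroxybenzoate
Product: 12 (2S)-1-[(4E,6E,8E)-dodeca-4,6,8-trien-1-yloxy]-3-hydroxypropan-2-yl 4-hydroxybenzoate
Conditions: BF3·OEt2 (0.3 equiv), MeOH (20 equiv), CH2Cl2, 0 °C, 30–60 min; cold NaHCO3; fast chromatography on boric-acid-treated silica
Reagents that add atoms: none
Why: acid-catalysed SN1 detritylation with methanol as trityl-cation trap at 0 °C, the standard way to unmask 1-O-alkyl-2-O-acyl-3-O-trityl glycerols without 2→3 acyl migration; C2 is untouched, and the descriptor changes from R to S only because CH2OH ranks below CH2O-alkyl.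

## Compound list

1 | (2E,4E)-octa-2,4-dienal | CCC/C=C/C=C/C=O | starting material
2 | (1E,3E,5E)-1-iodonona-1,3,5-triene | CCC/C=C/C=C/C=C/I | intermediate
3 | ethyl 3-iodopropanoate | CCOC(=O)CCI | starting material
4 | (3-ethoxy-3-oxopropyl)zinc iodide (zinc homoenolate, not isolated) | CCOC(=O)CC[Zn]I | intermediate
5 | ethyl (4E,6E,8E)-dodeca-4,6,8-trienoate | CCC/C=C/C=C/C=C/CCC(=O)OCC | intermediate
6 | (4E,6E,8E)-dodeca-4,6,8-trien-1-ol | CCC/C=C/C=C/C=C/CCCO | intermediate
7 | (S)-glycidyl trityl ether, (2S)-2-[(trityloxy)methyl]oxirane | C1[C@@H](COC(c2ccccc2)(c2ccccc2)c2ccccc2)O1 | starting material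
8 | sodium (4E,6E,8E)-dodeca-4,6,8-trien-1-olate (not isolated) | CCC/C=C/C=C/C=C/CCC[O-].[Na+] | intermediate
9 | (2S)-1-[(4E,6E,8E)-dodeca-4,6,8-trien-1-yloxy]-3-(trityloxy)propan-2-ol | CCC/C=C/C=C/C=C/CCCOC[C@@H](COC(c1ccccc1)(c1ccccc1)c1ccccc1)O | intermediate
10 | 4-hydroxybenzoic acid | OC(=O)c1ccc(O)cc1 | starting material
11 | (2R)-1-[(4E,6E,8E)-dodeca-4,6,8-trien-1-yloxy]-3-(trityloxy)propan-2-yl 4-hydroxybenzoate | CCC/C=C/C=C/C=C/CCCOC[C@H](COC(c1ccccc1)(c1ccccc1)c1ccccc1)OC(=O)c1ccc(O)cc1 | intermediate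
12 | (2S)-1-[(4E,6E,8E)-dodeca-4,6,8-trien-1-yloxy]-3-hydroxypropan-2-yl 4-hydroxybenzoate (CNP0352133.1) | CCC/C=C/C=C/C=C/CCCOC[C@H](CO)OC(=O)c1ccc(O)cc1 | target

## Step count and risks

Total steps: 6. Longest linear sequence: 6 (1 → 2 → 5 → 6 → 9 → 11 → 12).

Steps most likely to fail:

Step 2. The iodotriene 2 is light- and air-sensitive, and the coupling may be slow or erode the alkene geometry. The fallback sets out from 1 and comes back at 5. Vinylmagnesium bromide is added to 1 (THF, −78 °C, 1,2-addition) to give (4E,6E)-deca-1,4,6-trien-3-ol F1. A Johnson–Claisen rearrangement with triethyl orthoacetate (cat. propanoic acid, 135 °C) then engages the unsubstituted vinyl terminus through a chair transition state, creates the (4E)-alkene and delivers 5 directly. Neither 2 nor any cross-coupling is needed.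

Step 5. The secondary alcohol is flanked by a bulky trityloxymethyl group, the acid carries a free phenol, and DIAD is a potential dienophile toward the triene. The fallback sets out from 6 and comes back at 11. Alkoxide 8 opens (R)-glycidyl trityl ether (the commercial enantiomer of 7, C1[C@H](COC(c2ccccc2)(c2ccccc2)c2ccccc2)O1) as in step 4 to give (2R)-1-[(4E,6E,8E)-dodeca-4,6,8-trien-1-yloxy]-3-(trityloxy)propan-2-ol F2. This is acylated with retention by 4-acetoxybenzoic acid (EDC·HCl, DMAP, CH2Cl2, 0 °C to rt) to give (2R)-1-[(4E,6E,8E)-dodeca-4,6,8-trien-1-yloxy]-3-(trityloxy)propan-2-yl 4-acetoxybenzoate F3. The aryl acetate is then removed selectively with hydrazine acetate (DMF, 0 °C); the primary oxygen is still tritylated, so no acyl migration is possible, and the product is 11.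

Step 6. Acid can cause 2→3 acyl migration or damage the triene. The fallback sets out from 9 and comes back at 12. The trityl group is removed before any acyl group is present (cat. TsOH, MeOH/CH2Cl2, rt) to give (2R)-3-[(4E,6E,8E)-dodeca-4,6,8-trien-1-yloxy]propane-1,2-diol F4. The primary OH is silylated selectively (TBSCl, imidazole, CH2Cl2, −20 to 0 °C) to give (2S)-1-[(tert-butyldimethylsilyl)oxy]-3-[(4E,6E,8E)-dodeca-4,6,8-trien-1-yloxy]propan-2-ol F5. The same invertive Mitsunobu esterification with 10 gives (2R)-1-[(tert-butyldimethylsilyl)oxy]-3-[(4E,6E,8E)-dodeca-4,6,8-trien-1-yloxy]propan-2-yl 4-hydroxybenzoate F6. The primary OH is finally released with HF·pyridine buffered with pyridine (THF, 0 °C), a deprotection that leaves 2-acyl glycerols unmigrated, to give 12.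

## Further compounds

F1 | step 2 | (4E,6E)-deca-1,4,6-trien-3-ol | CCC/C=C/C=C/C(O)C=C
F2 | step 5 | (2R)-1-[(4E,6E,8E)-dodeca-4,6,8-trien-1-yloxy]-3-(trityloxy)propan-2-ol | CCC/C=C/C=C/C=C/CCCOC[C@H](COC(c1ccccc1)(c1ccccc1)c1ccccc1)O
F3 | step 5 | (2R)-1-[(4E,6E,8E)-dodeca-4,6,8-trien-1-yloxy]-3-(trityloxy)propan-2-yl 4-acetoxybenzoate | CCC/C=C/C=C/C=C/CCCOC[C@H](COC(c1ccccc1)(c1ccccc1)c1ccccc1)OC(=O)c1ccc(OC(C)=O)cc1
F4 | step 6 | (2R)-3-[(4E,6E,8E)-dodeca-4,6,8-trien-1-yloxy]propane-1,2-diol | CCC/C=C/C=C/C=C/CCCOC[C@@H](CO)O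
F5 | step 6 | (2S)-1-[(tert-butyldimethylsilyl)oxy]-3-[(4E,6E,8E)-dodeca-4,6,8-trien-1-yloxy]propan-2-ol | CCC/C=C/C=C/C=C/CCCOC[C@@H](CO[Si](C)(C)C(C)(C)C)O
F6 | step 6 | (2R)-1-[(tert-butyldimethylsilyl)oxy]-3-[(4E,6E,8E)-dodeca-4,6,8-trien-1-yloxy]propan-2-yl 4-hydroxybenzoate | CCC/C=C/C=C/C=C/CCCOC[C@H](CO[Si](C)(C)C(C)(C)C)OC(=O)c1ccc(O)cc1
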